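The route rests on disconnecting the eleven-membered ring at the bond between its methylene-bearing carbon and the neighbouring acetoxy-bearing carbon, the C(=CH2)–CH(OAc) unit. In the key step a twelve-membered 2-methylene oxacycle, in which these two carbons are linked through the ring oxygen, contracts by a tin–lithium-exchange-triggered 1,2-vinyl (Wittig-type) shift: the oxygen leaves the ring to become the carbinol oxygen, and the carbocycle, the exocyclic methylene and the allylic alcohol arise in one operation. The precursor is the enol ether of an α-stannyl macrolactone, closed by intramolecular B-alkyl Suzuki coupling onto a cis-fused bicyclic dienyl triflate obtained by organocatalytic desymmetrisation of a cyclohexadienone.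

Key step: step 12

Remarks on the chemistry. The sense of induction in step 4 is set through the enamine of the diarylprolinol silyl ether; the route is written for the catalyst enantiomer that gives the drawn configuration. All compounds from the stannyl ester to the first eleven-membered alcohol are carried as both epimers at the stannyl-bearing (later carbinol) carbon; this converges at the enone and the centre is then set by reagent control.

Step 1
Reactants: 1 2-methylpent-4-enal (racemic); 2 but-3-en-2-one (methyl vinyl ketone)
Product: 4 4-allyl-4-methylcyclohex-2-en-1-one (racemic), via keto aldehyde 3 (not isolated)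
Conditions: H2SO4 (cat.), PhMe, 45 °C then reflux (Dean–Stark)
Reagents that add atoms: none
Why: Acid-catalysed Michael addition of the aldehyde enol to the enone followed by intramolecular aldol condensation (Robinson annulation) should give the 4,4-disubstituted cyclohexenone; its racemic quaternary carbon loses stereogenicity in step 2.

Step 2
Reactants: 4 4-allyl-4-methylcyclohex-2-en-1-one
Product: 5 4-allyl-4-methylcyclohexa-2,5-dien-1-one
Conditions: DDQ, 1,4-dioxane, reflux
Reagents that add atoms: none
Why: DDQ dehydrogenation of a 4,4-disubstituted cyclohexenone should give the achiral cross-conjugated dienone, the isolated allyl group being inert.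

Step 3
Reactants: 5 4-allyl-4-methylcyclohexa-2,5-dien-1-one
Product: 6 4-(1-methyl-4-oxocyclohexa-2,5-dien-1-yl)butanal
Conditions: Rh(acac)(CO)2 (1 mol %), Xantphos, CO/H2 (syngas, 10 bar), PhMe, 70 °C
Reagents that add atoms: carbon monoxide [C-]#[O+]
Why: Linear-selective hydroformylation (wide-bite-angle diphosphine) should convert only the monosubstituted alkene, the electron-poor disubstituted dienone alkenes being unreactive.

Step 4
Reactants: 6 4-(1-methyl-4-oxocyclohexa-2,5-dien-1-yl)butanal
Product: 7 (1R,3aS,7aS)-3a-methyl-6-oxo-2,3,3a,6,7,7a-hexahydro-1H-indene-1-carbaldehyde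
Conditions: α,α-diphenylprolinol trimethylsilyl ether (10 mol %, the enantiomer that delivers 7), PhCO2H (10 mol %), MeCN, 0 °C
Reagents that add atoms: none
Why: Enamine-catalysed desymmetrising intramolecular Michael addition (5-exo-trig) should attack one enantiotopic enone arm under catalyst control, which sets the quaternary carbon; the three-carbon tether enforces the cis ring fusion, and the formyl-bearing centre equilibrates through the enamine to the exo epimer (cis to the angular methyl and the ring-fusion hydrogen).

Step 5
Reactants: 7 bicyclic enone aldehyde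
Product: 8 (1R,3aS,7aS)-3a-methyl-6-oxo-2,3,3a,6,7,7a-hexahydro-1H-indene-1-carboxylic acid
Conditions: NaClO2, NaH2PO4, 2-methylbut-2-ene, t-BuOH/H2O, 0 °C to rt
Reagents that add atoms: sodium chlorite [Na+].[O-]Cl=O
Why: Pinnick oxidation should convert the aldehyde to the acid without touching the enone, and no stereocentre is affected.

Step 6
Reactants: 9 (R)-3,7-dimethylocta-1,6-diene ((R)-β-citronellene)
Product: 11 (R)-4-methylhex-5-enal, via ozonide 10 (not isolated)
Conditions: O3 (1 equiv, Sudan Red 7B as end-point indicator), CH2Cl2, −78 °C; then PPh3, −78 °C to rt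
Reagents that add atoms: ozone [O-][O+]=O
Why: Ozonolysis should cleave the electron-rich trisubstituted alkene much faster than the monosubstituted one; the methyl-bearing stereocentre of the chain comes from the chiral pool and is untouched.

Step 7
Reactants: 8 bicyclic enone acid; 11 (R)-4-methylhex-5-enal
Product: 14 (4R)-4-methyl-1-(tributylstannyl)hex-5-en-1-yl ester of acid 8 (both epimers at the stannyl carbon), via acid chloride 12 (not isolated), via stannyl alkoxide 13 (not isolated)
Conditions: 8, (COCl)2, DMF (cat.), CH2Cl2, 0 °C to rt, evaporate; separately Bu3SnH, LiN(iPr)2, THF, 0 °C, then 11, −78 °C; then 12 in THF, −78 to −40 °C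
Reagents that add atoms: tributylstannyllithium [Li][Sn](CCCC)(CCCC)CCCC
Why: 1,2-Addition of the stannyl anion to the aldehyde and O-acylation of the labile α-stannyl alkoxide in situ is the standard entry to α-acyloxy stannanes; the new carbinol centre is not controlled and is reset in steps 13 and 14.

Step 8
Reactants: 14 α-stannyl ester
Product: 16 7-methyl derivative of 14, the 3a,7-dimethyl-6-oxo ester (both epimers at C-7), via lithium enolate 15 (not isolated)
Conditions: LiN(iPr)2 (1.05 equiv), THF, −78 °C; MeI, −78 to −40 °C
Reagents that add atoms: iodomethane CI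
Why: Kinetic α'-deprotonation of the enone at the CH2 between the carbonyl and the ring fusion (more acidic than the ester α-hydrogen) and C-methylation should install the methyl group; its centre becomes trigonal in step 9.

Step 9
Reactants: 16 methylated enone ester
Product: 18 dienyl triflate, the 3a,7-dimethyl-6-(trifluoromethylsulfonyloxy)-2,3,3a,7a-tetrahydro-1H-indene-1-carboxylate ester, via potassium dienolate 17 (not isolated)
Conditions: KN(SiMe3)2, THF, −78 °C; PhNTf2, −78 to 0 °C
Reagents that add atoms: N-phenylbis(trifluoromethanesulfonimide) O=S(=O)(N(c1ccccc1)S(=O)(=O)C(F)(F)F)C(F)(F)F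
Why: The ketone has a single enolisable position, so enolate O-triflation should fix the tetrasubstituted ring alkene unambiguously as part of a 2-triflyloxy-1,3-diene.

Step 10
Reactants: 18 dienyl triflate ester
Product: 20 twelve-membered α-stannyl lactone fused to the cis-bicyclic 4,6-diene (both epimers at the stannyl carbon), via alkylborane 19 (not isolated)
Conditions: 9-BBN, THF, 0 °C to rt; then slow addition to Pd(dppf)Cl2 (15 mol %), AsPh3, Cs2CO3, DMF/THF/H2O, 50 °C, high dilution
Reagents that add atoms: none
Why: Anti-Markovnikov hydroboration of the only unhindered alkene and intramolecular B-alkyl Suzuki–Miyaura coupling with the dienyl triflate should close the twelve-membered lactone ring; the α-oxy tributylstannane does not transmetalate under these conditions.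

Step 11
Reactants: 20 twelve-membered α-stannyl lactone
Product: 21 twelve-membered 2-methylene oxacycle (exocyclic enol ether, α-stannyl on the other oxygen-bearing carbon)
Conditions: Cp2TiMe2 (3 equiv), PhMe, 75 °C, dark; basic alumina work-up
Reagents that add atoms: dimethyltitanocene C[Ti](C)(C1C=CC=C1)C1C=CC=C1
Why: Petasis methylenation of the lactone carbonyl, the only carbonyl group present, should give the enol ether under non-basic conditions that tolerate the stannane and the diene.

Step 12
Reactants: 21 twelve-membered 2-methylene oxacycle
Product: 23 eleven-membered carbocyclic allylic alcohol with the exocyclic methylene next to the carbinol (both carbinol epimers), via alkoxyalkyllithium 22 (not isolated)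
Conditions: n-BuLi (1.2 equiv), THF, −78 °C, then to −20 °C; H2O
Reagents that add atoms: none
Why: Proposed new method: tin–lithium exchange should give the non-stabilised α-alkoxy organolithium 22, whose carbanion attacks the oxygen-bearing carbon of the adjacent enol ether to form an oxiranylmethyl anion that opens at once to the allylic alkoxide, i.e. a [1,2]-Wittig rearrangement with alkenyl migration in which the ring oxygen leaves the ring and the twelve-membered oxacycle becomes the eleven-membered carbocycle. The closest known reactions are the [1,2]-Wittig vinyl migration of lithiated benzyl vinyl ethers and Wittig rearrangements of α-alkoxy organolithiums generated from stannanes; here the carbanion is not benzylic and the ether is macrocyclic. The only ring closed is the transient oxirane (3-exo-trig), and its opening by β-elimination makes the new C–C bond of the eleven-membered ring permanent. The carbinol stereocentre arises from an epimeric stannane and is not controlled here; it is reset in steps 13 and 14. The step needs the 1,2-shift to outrun proton transfer to the carbanion and needs a substrate free of electrophiles, which is secured by the prior methylenation of the only carbonyl group and by running the exchange at −78 °C.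

Step 13
Reactants: 23 eleven-membered allylic alcohol (both epimers)
Product: 24 eleven-membered α-methylene ketone
Conditions: Dess–Martin periodinane, NaHCO3, CH2Cl2, 0 °C
Reagents that add atoms: none
Why: Dess–Martin oxidation of the secondary allylic alcohol should converge both epimers to one cross-conjugated enone under neutral conditions that spare the diene.

Step 14
Reactants: 24 eleven-membered α-methylene ketone
Product: 25 (R)-configured allylic alcohol
Conditions: (S)-2-methyl-CBS-oxazaborolidine (20 mol %), catecholborane, PhMe, −78 °C; then MeOH, aq. NaHCO3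
Reagents that add atoms: none
Why: Corey–Bakshi–Shibata reduction should proceed 1,2 with the alkenyl group as the large substituent, so that the (S)-catalyst sets the (R)-carbinol by reagent control.

Step 15
Reactants: 25 (R)-allylic alcohol
Product: 26 (R)-allylic acetate of the tricyclic triene
Conditions: Ac2O, pyridine, DMAP (cat.), CH2Cl2, 0 °C to rt
Reagents that add atoms: acetic anhydride CC(=O)OC(C)=O
Why: Standard acylation of the only hydroxyl group, with retention at the carbinol carbon.

Step 16
Reactants: 26 triene acetate
Product: 27 vinyl epoxide (epoxide across the disubstituted ring alkene, on the face opposite the angular methyl)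
Conditions: (S,S)-Mn(salen)Cl (salen = N,N'-bis(3,5-di-tert-butylsalicylidene)cyclohexane-1,2-diamine dianion; 5 mol %), NaOCl (aq., pH 11.3), 4-phenylpyridine N-oxide, CH2Cl2, 0 °C
Reagents that add atoms: sodium hypochlorite [Na+].[O-]Cl
Why: Jacobsen epoxidation is selective for a conjugated cis-disubstituted alkene over the tetrasubstituted and the isolated 1,1-disubstituted alkenes, and since this alkene is flanked by a quaternary carbon and a trigonal carbon as in 2,2-dimethylchromene, the (S,S)-catalyst should set both epoxide carbons on the face anti to the angular methyl.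

Step 17
Reactants: 27 vinyl epoxide
Product: 28 target compound CNP0192310.2
Conditions: rac-Co(salen)OAc (5 mol %), H2O (5 equiv), THF, 0 °C to rt
Reagents that add atoms: water O
Why: Cobalt–salen-catalysed hydrolytic epoxide opening should occur by SN2 attack at the allylic carbon (the other epoxide carbon is neopentyl) with inversion, giving the trans-diol with the allylic hydroxyl cis to the angular methyl, under neutral conditions that spare the acetate.

Compound list

1 | 2-methylpent-4-enal (racemic) | C=CCC(C)C=O | starting material
2 | but-3-en-2-one (methyl vinyl ketone) | CC(=O)C=C | starting material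
3 | 2-methyl-2-(3-oxobutyl)pent-4-enal (racemic Michael adduct) | C=CCC(C)(C=O)CCC(C)=O | intermediate
4 | 4-allyl-4-methylcyclohex-2-en-1-one (racemic) | C=CCC1(C)CCC(=O)C=C1 | intermediate
5 | 4-allyl-4-methylcyclohexa-2,5-dien-1-one | C=CCC1(C)C=CC(=O)C=C1 | intermediate
6 | 4-(1-methyl-4-oxocyclohexa-2,5-dien-1-yl)butanal | O=CCCCC1(C)C=CC(=O)C=C1 | intermediate
7 | (1R,3aS,7aS)-3a-methyl-6-oxo-2,3,3a,6,7,7a-hexahydro-1H-indene-1-carbaldehyde (cis-fused; formyl cis to the angular methyl and the ring-fusion hydrogen) | O=C1C[C@H]2[C@H](C=O)CC[C@@]2(C)C=C1 | intermediate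
8 | (1R,3aS,7aS)-3a-methyl-6-oxo-2,3,3a,6,7,7a-hexahydro-1H-indene-1-carboxylic acid | O=C1C[C@H]2[C@H](C(=O)O)CC[C@@]2(C)C=C1 | intermediate
9 | (R)-3,7-dimethylocta-1,6-diene ((R)-β-citronellene) | CC(C)=CCC[C@@H](C)C=C | starting material
10 | 3,3-dimethyl-5-[(3R)-3-methylpent-4-en-1-yl]-1,2,4-trioxolane (ozonide) | CC1(C)OOC(CC[C@@H](C)C=C)O1 | intermediate
11 | (R)-4-methylhex-5-enal | O=CCC[C@@H](C)C=C | intermediate
12 | (1R,3aS,7aS)-3a-methyl-6-oxo-2,3,3a,6,7,7a-hexahydro-1H-indene-1-carbonyl chloride | O=C1C[C@H]2[C@H](C(=O)Cl)CC[C@@]2(C)C=C1 | intermediate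
13 | lithium (4R)-4-methyl-1-(tributylstannyl)hex-5-en-1-olate (both C-1 epimers) | [Li+].[O-]C(CC[C@@H](C)C=C)[Sn](CCCC)(CCCC)CCCC | intermediate
14 | (4R)-4-methyl-1-(tributylstannyl)hex-5-en-1-yl ester of acid 8 (core stereocentres as in 8; both epimers at the stannyl carbon) | O=C1C[C@H]2[C@H](C(=O)OC(CC[C@@H](C)C=C)[Sn](CCCC)(CCCC)CCCC)CC[C@@]2(C)C=C1 | intermediate
15 | lithium cross-conjugated dienolate of 14 (enolate double bond towards the CH next to the ring fusion) | [Li+].[O-]C1=C[C@H]2[C@H](C(=O)OC(CC[C@@H](C)C=C)[Sn](CCCC)(CCCC)CCCC)CC[C@@]2(C)C=C1 | intermediate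
16 | 7-methyl derivative of 14: (4R)-4-methyl-1-(tributylstannyl)hex-5-en-1-yl 3a,7-dimethyl-6-oxo-2,3,3a,6,7,7a-hexahydro-1H-indene-1-carboxylate (core as in 8; both epimers at C-7 and at the stannyl carbon) | O=C1C(C)[C@H]2[C@H](C(=O)OC(CC[C@@H](C)C=C)[Sn](CCCC)(CCCC)CCCC)CC[C@@]2(C)C=C1 | intermediate
17 | potassium dienolate of 16 (tetrasubstituted enolate double bond between C-6 and C-7) | [K+].[O-]C1=C(C)[C@H]2[C@H](C(=O)OC(CC[C@@H](C)C=C)[Sn](CCCC)(CCCC)CCCC)CC[C@@]2(C)C=C1 | intermediate
18 | (4R)-4-methyl-1-(tributylstannyl)hex-5-en-1-yl 3a,7-dimethyl-6-(trifluoromethylsulfonyloxy)-2,3,3a,7a-tetrahydro-1H-indene-1-carboxylate (4,6-diene; core as in 8; both epimers at the stannyl carbon) | O=S(=O)(OC1=C(C)[C@H]2[C@H](C(=O)OC(CC[C@@H](C)C=C)[Sn](CCCC)(CCCC)CCCC)CC[C@@]2(C)C=C1)C(F)(F)F | intermediate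
19 | 9-BBN adduct of 18 (boron on the terminal chain carbon) | O=S(=O)(OC1=C(C)[C@H]2[C@H](C(=O)OC(CC[C@@H](C)CCB3C4CCCC3CCC4)[Sn](CCCC)(CCCC)CCCC)CC[C@@]2(C)C=C1)C(F)(F)F | intermediate
20 | twelve-membered α-stannyl lactone: the ester carbonyl on C-1 and C-6 of the cis-fused 3a,7-dimethyl-2,3,3a,7a-tetrahydro-1H-indene (4,6-diene) are bridged by O–CH(SnBu3)–CH2–CH2–CH(CH3)–CH2–CH2 (chain methyl centre from (R)-11; both epimers at the stannyl carbon) | O=C1OC([Sn](CCCC)(CCCC)CCCC)CC[C@@H](C)CCC2=C(C)[C@H]3[C@H]1CC[C@@]3(C)C=C2 | intermediate
21 | twelve-membered 2-methylene oxacycle: lactone 20 with C=O replaced by C=CH2 (cyclic enol ether; both epimers at the stannyl carbon) | C=C1OC([Sn](CCCC)(CCCC)CCCC)CC[C@@H](C)CCC2=C(C)[C@H]3[C@H]1CC[C@@]3(C)C=C2 | intermediate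
22 | α-alkoxy organolithium from 21 (lithium in place of tributylstannyl) | C=C1OC([Li])CC[C@@H](C)CCC2=C(C)[C@H]3[C@H]1CC[C@@]3(C)C=C2 | intermediate
23 | eleven-membered carbocyclic allylic alcohol: exocyclic methylene carbon bonded to the cyclopentane carbon and to the carbinol carbon; tricyclic 5-6-11 skeleton with the ring diene (both carbinol epimers) | C=C1C(O)CC[C@@H](C)CCC2=C(C)[C@H]3[C@H]1CC[C@@]3(C)C=C2 | intermediate
24 | eleven-membered α-methylene ketone (ketone in place of the carbinol of 23) | C=C1C(=O)CC[C@@H](C)CCC2=C(C)[C@H]3[C@H]1CC[C@@]3(C)C=C2 | intermediate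
25 | (R)-carbinol epimer of 23 | C=C1[C@H](O)CC[C@@H](C)CCC2=C(C)[C@H]3[C@H]1CC[C@@]3(C)C=C2 | intermediate
26 | acetate of 25 (tricyclic triene acetate) | C=C1[C@H](OC(C)=O)CC[C@@H](C)CCC2=C(C)[C@H]3[C@H]1CC[C@@]3(C)C=C2 | intermediate
27 | epoxide of 26 across the disubstituted ring alkene, oxygen anti to the angular methyl | C=C1[C@H](OC(C)=O)CC[C@@H](C)CCC2=C(C)[C@H]3[C@H]1CC[C@@]3(C)[C@H]4O[C@H]42 | intermediate
28 | target CNP0192310.2: trans-diol from 27 (allylic hydroxyl cis to the angular methyl, the other trans to it), (R)-allylic acetate, exocyclic methylene, tetrasubstituted ring alkene | C=C1[C@H](OC(C)=O)CC[C@@H](C)CCC2=C(C)[C@H]3[C@H]1CC[C@@]3(C)[C@@H](O)[C@@H]2O | target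

Total step count: 17. Longest linear sequence: 16 steps (steps 1 to 5 and 7 to 17; step 6 is a one-step side branch).

Steps most likely to fail

Step 12 (Proposed new method). The carbanion may be quenched by transannular proton transfer from the doubly allylic ring-fusion C–H, or the attack on the unactivated enol ether may be too slow for any migration to occur. The fallback uses known chemistry and sets out from lactone 20, leaving out step 11. Tin–lithium exchange (MeLi, THF, −100 °C) should give the α-acyloxy organolithium F1, which undergoes the established anionic 1,2-acyl shift from oxygen to carbon and so contracts the lactone to the eleven-membered α-hydroxy ketone F2. Wittig methylenation of F2 (Ph3P=CH2 in excess, THF, 0 °C to rt) brings the route back at alcohol 23.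

Step 10. Intermolecular coupling may compete with ring closure, the alkylborane may be protonated, or the hindered triflate and the ester may be hydrolysed by the aqueous base. The fallback sets out from triflate 18 and avoids base altogether. Hydrozirconation of the terminal alkene (Cp2Zr(H)Cl, THF, rt) gives the alkylzirconocene chloride F3, transmetalation with ZnCl2 gives the alkylzinc chloride F4, and a Negishi macrocyclisation (Pd(PPh3)4, THF, 45 °C, high dilution) returns to lactone 20.

Step 17. Ionisation of the vinyl epoxide to an allyl cation may erode regio- and stereocontrol, with attack under retention or at the tertiary allylic terminus. The fallback sets out from epoxide 27 and sets the allylic carbinol by directed reduction instead of by inversion. Acid hydrolysis (HClO4 cat., THF/H2O, 0 °C) gives the 1,2-diol as a mixture of 28 and its epimer at the allylic carbinol, the cis-diol F5. MnO2 (CH2Cl2, rt) oxidises the allylic hydroxyl of both to the single hydroxy enone F6. Hydroxyl-directed reduction (Me4NBH(OAc)3, MeCN/AcOH, −20 °C) then delivers hydride from the face of the neighbouring hydroxyl and should give the trans-diol 28.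

Further compounds
F1 | step 12 | α-acyloxy organolithium from 20 (lithium in place of tributylstannyl) | O=C1OC([Li])CC[C@@H](C)CCC2=C(C)[C@H]3[C@H]1CC[C@@]3(C)C=C2
F2 | step 12 | eleven-membered α-hydroxy ketone (ketone on the carbon bonded to the cyclopentane, hydroxyl on the next ring carbon; both carbinol epimers) | O=C1C(O)CC[C@@H](C)CCC2=C(C)[C@H]3[C@H]1CC[C@@]3(C)C=C2
F3 | step 10 | alkylzirconocene chloride from 18 (Cp2ZrCl on the terminal chain carbon) | O=S(=O)(OC1=C(C)[C@H]2[C@H](C(=O)OC(CC[C@@H](C)CC[Zr](Cl)(C3C=CC=C3)C3C=CC=C3)[Sn](CCCC)(CCCC)CCCC)CC[C@@]2(C)C=C1)C(F)(F)F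
F4 | step 10 | alkylzinc chloride from F3 (ZnCl on the terminal chain carbon) | O=S(=O)(OC1=C(C)[C@H]2[C@H](C(=O)OC(CC[C@@H](C)CC[Zn]Cl)[Sn](CCCC)(CCCC)CCCC)CC[C@@]2(C)C=C1)C(F)(F)F
F5 | step 17 | cis-diol, the epimer of 28 at the allylic carbinol carbon | C=C1[C@H](OC(C)=O)CC[C@@H](C)CCC2=C(C)[C@H]3[C@H]1CC[C@@]3(C)[C@@H](O)[C@H]2O
F6 | step 17 | α'-hydroxy enone (allylic carbinol of 28 oxidised to the conjugated ketone) | C=C1[C@H](OC(C)=O)CC[C@@H](C)CCC2=C(C)[C@H]3[C@H]1CC[C@@]3(C)[C@@H](O)C2=O
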